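**Plan**

1. Indenone numbering: In1 (C=O), In2 (guaiazulen-3-yl), In3 (CH3), In3a, In4 (CHO), In7 (CH3), In7a. The tetrasubstituted In2=In3 bond lies in the five-membered ring, so In1 (on In2) and In3a (on In3) are cis and the In3 methyl group is trans to In1. The ring is therefore the outcome of an anti addition of the In1 carbon and of CH3 across an alkyne that joins In3a to the five-membered ring of the azulene.
2. Retrosynthetic cuts, in order: In4 CHO back to a dioxolane and In1 C=O back to the carbinol; then In1–In2 and In3–CH3 together, which opens the five-membered ring to a 2-alkynylbenzaldehyde and methylboronic acid; then the In3a–alkyne bond; then the alkyne terminus (from guaiazulene-3-carbaldehyde) and, on the benzene, the In7a formyl group and the bromine.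
3. Forward: benzene ring and azulene are bought. 3-Iodo-4-methylbenzaldehyde is acetalised, brominated between iodine and acetal, and formylated at the iodine position, so that the azulene never meets an organometallic base. Guaiazulene is formylated and homologated to the terminal alkyne. The halves are coupled, the five-membered carbocycle (the only ring made) closes in the palladium-catalysed methylative cyclisation, and oxidation and acetal cleavage finish the route.
4. Stereochemistry: the target has no stereocentre. The In2=In3 geometry is imposed by the ring; the In1 carbinol centre of the cyclisation product is formed racemic and is removed by the oxidation.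

Key step: step 7

Assumption: 3-iodo-4-methylbenzaldehyde is taken as a purchasable building block, like guaiazulene, methylboronic acid and the diazophosphonate; guaiazulen-3-yl stands for 3,8-dimethyl-5-(propan-2-yl)azulen-1-yl, i.e. guaiazulene bonded through its unsubstituted five-ring carbon C3.

**Route**

Step 1
Reactants: 1 3-iodo-4-methylbenzaldehyde
Product: 2 2-(3-iodo-4-methylphenyl)-1,3-dioxolane
Conditions: HOCH2CH2OH (3 equiv), p-TsOH·H2O (cat.), toluene, reflux, Dean–Stark trap
Reagents that add atoms: ethylene glycol, OCCO
Why: Acid-catalysed acetalisation driven by azeotropic removal of water should mask the future In4 aldehyde and at the same time provide an oxygen donor for the lithiation that follows.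

Step 2
Reactants: 2 2-(3-iodo-4-methylphenyl)-1,3-dioxolane
Product: 4 2-(2-bromo-3-iodo-4-methylphenyl)-1,3-dioxolane, via aryllithium 3 (not isolated)
Conditions: lithium 2,2,6,6-tetramethylpiperidide (1.2 equiv), THF, −78 °C; BrCl2CCCl2Br, −78 °C to rt
Reagents that add atoms: 1,2-dibromo-1,1,2,2-tetrachloroethane, BrC(Cl)(Cl)C(Cl)(Cl)Br
Why: Directed ortho-lithiation should take the ring C–H flanked by iodine (inductive acidification) and the acetal (lithium coordination), since an amide base does not exchange the halogen and at −78 °C the ortho-iodo aryllithium should be brominated before it loses LiI.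

Step 3
Reactants: 4 2-(2-bromo-3-iodo-4-methylphenyl)-1,3-dioxolane
Product: 7 2-bromo-3-(1,3-dioxolan-2-yl)-6-methylbenzaldehyde, via arylmagnesium chloride 5 (not isolated), via magnesium hemiaminalate 6 (not isolated)
Conditions: i-PrMgCl·LiCl (1.1 equiv), THF, −30 °C; DMF, −30 to 0 °C; aq NH4Cl
Reagents that add atoms: N,N-dimethylformamide, CN(C)C=O
Why: Iodine–magnesium exchange with the turbo-Grignard reagent is far faster than bromine–magnesium exchange, the ortho-bromo arylmagnesium is stable at this temperature, and Bouveault formylation with DMF should place the In7a aldehyde next to the methyl group.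

Step 4
Reactants: 8 guaiazulene [1,4-dimethyl-7-(propan-2-yl)azulene]
Product: 10 guaiazulene-3-carbaldehyde [3,8-dimethyl-5-(propan-2-yl)azulene-1-carbaldehyde], via iminium salt 9 (not isolated)
Conditions: POCl3, DMF, 0 °C to rt; 2 M aq NaOH
Reagents that add atoms: N,N-dimethylformamide, CN(C)C=O; water, O
Why: Vilsmeier–Haack formylation should attack C3, the only unsubstituted nucleophilic position of the five-membered ring, and basic hydrolysis of the iminium salt frees the aldehyde.

Step 5
Reactants: 10 guaiazulene-3-carbaldehyde; 11 dimethyl (1-diazo-2-oxopropyl)phosphonate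
Product: 12 3-ethynylguaiazulene [1-ethynyl-3,8-dimethyl-5-(propan-2-yl)azulene]
Conditions: K2CO3 (2 equiv), MeOH/THF, 0 °C to rt, argon, dark
Reagents that add atoms: dimethyl (1-diazo-2-oxopropyl)phosphonate (11), COP(=O)(OC)C(=[N+]=[N-])C(C)=O
Why: The Ohira–Bestmann variant of the Seyferth–Gilbert homologation should convert the aryl aldehyde into the terminal alkyne under mild carbonate conditions that the azulene tolerates.

Step 6
Reactants: 7 2-bromo-3-(1,3-dioxolan-2-yl)-6-methylbenzaldehyde; 12 3-ethynylguaiazulene
Product: 13 3-(1,3-dioxolan-2-yl)-2-[(guaiazulen-3-yl)ethynyl]-6-methylbenzaldehyde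
Conditions: Pd(PhCN)2Cl2 (3 mol %), [HP(t-Bu)3]BF4 (6 mol %), CuI (2 mol %), Et3N, 1,4-dioxane, rt to 45 °C, argon
Reagents that add atoms: none
Why: Sonogashira coupling should proceed at the C–Br bond, which the ortho-formyl group activates towards oxidative addition and which the bulky electron-rich phosphine can reach despite two ortho substituents, while a tertiary amine base and exclusion of oxygen avoid iminium formation and Glaser coupling.

Step 7
Reactants: 13 3-(1,3-dioxolan-2-yl)-2-[(guaiazulen-3-yl)ethynyl]-6-methylbenzaldehyde; 14 methylboronic acid
Product: 15 racemic 4-(1,3-dioxolan-2-yl)-2-(guaiazulen-3-yl)-3,7-dimethyl-1H-inden-1-ol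
Conditions: Pd(PPh3)4 (10 mol %), MeB(OH)2 (3 equiv), MeOH/1,4-dioxane (4:1), 70 °C, argon
Reagents that add atoms: methylboronic acid (14), CB(O)O
Why: Zerovalent palladium binds the alkyne and makes it nucleophilic by back-donation, so that In2 attacks the methanol-activated formyl carbon on the face away from the metal, leaving an alkenyl complex of divalent palladium at In3 and an alkoxide at In1; transmetalation from methylboronic acid and reductive elimination then form In3–CH3 and return zerovalent palladium. The closest known reaction type is the Pd(PPh3)4-catalysed anti-selective alkylative and arylative cyclisation of 2-alkynylbenzaldehydes and alkynals with organoboron reagents in methanol, which gives 2,3-disubstituted indenols. The five-membered ring closes through the In1–In2 bond, 5-exo-trig at the carbonyl group with both alkyne carbons inside the ring (5-endo-dig with respect to the alkyne). The In1 carbinol centre is formed without control, so 15 is racemic, which is harmless because step 8 removes it; the In2=In3 geometry is fixed by the ring. The step needs In2 rather than In3 to bond to carbon, only the In7a aldehyde to react and methyl transfer to outrun protonolysis: attack by In3 would give a strained benzocyclobutenol, the In4 formyl group is locked as the dioxolane, and the boronic acid is used in excess. Because the azulene donor makes In3 the electron-richer alkyne carbon, the closure relies on this ring-size constraint and on the metal-centred nucleophilicity of the palladium–alkyne complex, not on the polarity of the free alkyne.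

Step 8
Reactants: 15 racemic 4-(1,3-dioxolan-2-yl)-2-(guaiazulen-3-yl)-3,7-dimethyl-1H-inden-1-ol
Product: 16 4-(1,3-dioxolan-2-yl)-2-(guaiazulen-3-yl)-3,7-dimethyl-1H-inden-1-one
Conditions: MnO2 (activated, 15 equiv), CH2Cl2, rt
Reagents that add atoms: none
Why: MnO2 oxidation of a secondary alcohol that is both allylic and benzylic should give the indenone under neutral heterogeneous conditions that leave the azulene and the acetal alone, and it removes the only stereocentre.

Step 9
Reactants: 16 4-(1,3-dioxolan-2-yl)-2-(guaiazulen-3-yl)-3,7-dimethyl-1H-inden-1-one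
Product: 17 2-(guaiazulen-3-yl)-3,7-dimethyl-1-oxo-1H-indene-4-carbaldehyde (CNP0233877.0)
Conditions: 1 M aq HCl, THF, 0 °C to rt
Reagents that add atoms: water, O
Why: Acid-catalysed hydrolysis of the aryl dioxolane should free the In4 aldehyde, dilute acid protonating the azulene only reversibly and the indenone carrying no other acid-labile group.

**Compound list**

1 | 3-iodo-4-methylbenzaldehyde | Cc1ccc(C=O)cc1I | starting material
2 | 2-(3-iodo-4-methylphenyl)-1,3-dioxolane | Cc1ccc(C2OCCO2)cc1I | intermediate
3 | [2-(1,3-dioxolan-2-yl)-6-iodo-5-methylphenyl]lithium (aryllithium, not isolated) | [Li]c1c(C2OCCO2)ccc(C)c1I | intermediate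
4 | 2-(2-bromo-3-iodo-4-methylphenyl)-1,3-dioxolane | Cc1ccc(C2OCCO2)c(Br)c1I | intermediate
5 | [2-bromo-3-(1,3-dioxolan-2-yl)-6-methylphenyl]magnesium chloride (arylmagnesium chloride, not isolated) | Cl[Mg]c1c(C)ccc(C2OCCO2)c1Br | intermediate
6 | chloromagnesium [2-bromo-3-(1,3-dioxolan-2-yl)-6-methylphenyl](dimethylamino)methanolate (magnesium hemiaminalate, not isolated) | CN(C)C(O[Mg]Cl)c1c(C)ccc(C2OCCO2)c1Br | intermediate
7 | 2-bromo-3-(1,3-dioxolan-2-yl)-6-methylbenzaldehyde | O=Cc1c(C)ccc(C2OCCO2)c1Br | intermediate
8 | guaiazulene [1,4-dimethyl-7-(propan-2-yl)azulene] | c1cc(C)c2cc(C(C)C)ccc(C)c1-2 | starting material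
9 | N-{[3,8-dimethyl-5-(propan-2-yl)azulen-1-yl]methylidene}-N-methylmethanaminium dichlorophosphate (iminium salt, not isolated) | C[N+](C)=Cc1cc(C)c2cc(C(C)C)ccc(C)c1-2.[O-]P(=O)(Cl)Cl | intermediate
10 | guaiazulene-3-carbaldehyde [3,8-dimethyl-5-(propan-2-yl)azulene-1-carbaldehyde] | O=Cc1cc(C)c2cc(C(C)C)ccc(C)c1-2 | intermediate
11 | dimethyl (1-diazo-2-oxopropyl)phosphonate | COP(=O)(OC)C(=[N+]=[N-])C(C)=O | starting material
12 | 3-ethynylguaiazulene [1-ethynyl-3,8-dimethyl-5-(propan-2-yl)azulene] | C#Cc1cc(C)c2cc(C(C)C)ccc(C)c1-2 | intermediate
13 | 3-(1,3-dioxolan-2-yl)-2-[(guaiazulen-3-yl)ethynyl]-6-methylbenzaldehyde | O=Cc1c(C)ccc(C2OCCO2)c1C#Cc1cc(C)c2cc(C(C)C)ccc(C)c1-2 | intermediate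
14 | methylboronic acid | CB(O)O | starting material
15 | racemic 4-(1,3-dioxolan-2-yl)-2-(guaiazulen-3-yl)-3,7-dimethyl-1H-inden-1-ol | CC1=C(c2cc(C)c3cc(C(C)C)ccc(C)c2-3)C(O)c2c(C)ccc(C3OCCO3)c21 | intermediate
16 | 4-(1,3-dioxolan-2-yl)-2-(guaiazulen-3-yl)-3,7-dimethyl-1H-inden-1-one | CC1=C(c2cc(C)c3cc(C(C)C)ccc(C)c2-3)C(=O)c2c(C)ccc(C3OCCO3)c21 | intermediate
17 | 2-(guaiazulen-3-yl)-3,7-dimethyl-1-oxo-1H-indene-4-carbaldehyde (CNP0233877.0) | CC1=C(c2cc(C)c3cc(C(C)C)ccc(C)c2-3)C(=O)c2c(C)ccc(C=O)c21 | target

**Count and risks**

Total steps: 9. Longest linear sequence: 7 steps (1, 2, 3, 6, 7, 8, 9).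

Steps most likely to fail:

1. Step 7. The closure runs against the polarity of the donor-substituted alkyne and may be too slow. The formyl oxygen or methanol may instead add to the activated alkyne (6-endo oxycyclisation to an isochromene). The alkenylpalladium intermediate may also be protonated before the slow methyl transfer, giving the indenol without the In3 methyl group. A first adjustment inside the step would be PCy3 in place of PPh3 and trimethylboroxine as methyl source. The fallback changes the order of bond formation and uses syn carbopalladation. It sets out from 7 and 12 and returns at 16. Alkyne 12 is deprotonated (n-BuLi, THF, −78 °C) and methylated with MeI to 3-(prop-1-yn-1-yl)guaiazulene F1. Larock indenone annulation of 7 with F1 (Pd(OAc)2, Na2CO3, Bu4NCl, DMA, 100 °C) should then give 16 directly. In it the arylpalladium species from 7 adds syn to F1, with In3a bonding to the methyl-bearing carbon and palladium on the azulenyl-bearing carbon; this carbon adds to the neighbouring formyl group and β-hydride elimination gives the ketone. The indenol and its oxidation are skipped.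

2. Step 5. The formyl group of 10 is deactivated by the azulene donor and shielded by the peri methyl group, so addition of the diazophosphonate anion may stall; the electron-rich terminal alkyne may also oligomerise on concentration. The fallback avoids the aldehyde altogether. It sets out from 8 and returns at 12. Gold-catalysed C–H alkynylation of guaiazulene at C3 with 1-[(triisopropylsilyl)ethynyl]-1,2-benziodoxol-3(1H)-one (AuCl cat., Et2O/MeCN, rt) should give 3-[(triisopropylsilyl)ethynyl]guaiazulene F2. TBAF in THF at 0 °C then frees 12, which is used at once in step 6.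

3. Step 2. While the ortho-iodo aryllithium waits for the bromine source, iodine may migrate by halogen–lithium exchange with unreacted 2, LiI may be lost to an aryne, or deprotonation may stay incomplete or stray to the benzylic methyl group. The fallback never lets the aryllithium accumulate and introduces bromine by ipso substitution. It sets out from 2 and returns at 4. Compound 2 is lithiated with lithium 2,2,6,6-tetramethylpiperidide in the presence of B(Oi-Pr)3 (in situ quench, THF, −78 °C), and work-up near pH 6 should give [2-(1,3-dioxolan-2-yl)-6-iodo-5-methylphenyl]boronic acid F3. Bromodeboronation with 1,3-dibromo-5,5-dimethylhydantoin and catalytic NaOMe in MeCN then gives 4.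

**Further compounds**

F1 | step 7 | 3-(prop-1-yn-1-yl)guaiazulene [3,8-dimethyl-5-(propan-2-yl)-1-(prop-1-yn-1-yl)azulene] | CC#Cc1cc(C)c2cc(C(C)C)ccc(C)c1-2
F2 | step 5 | 3-[(triisopropylsilyl)ethynyl]guaiazulene | CC(C)[Si](C#Cc1cc(C)c2cc(C(C)C)ccc(C)c1-2)(C(C)C)C(C)C
F3 | step 2 | [2-(1,3-dioxolan-2-yl)-6-iodo-5-methylphenyl]boronic acid | OB(O)c1c(C2OCCO2)ccc(C)c1I
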